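# Proposed synthesis of CNP0103039.1 by auxiliary-controlled methylation of an acyclic enamine

## The problem

CNP0103039.1 is a trimeric acylphloroglucinol. A dearomatised ring A (a 2-acetyl-3,5-dihydroxycyclohexa-2,5-dienone), a central butanoylphloroglucinol ring B and a 2,2-dimethyl-2H-chromene ring C stand in a row, joined by two methylene bridges that both end on ring B.

The only stereocentre is C-4 of ring A, a quaternary carbon bearing methyl, geranyl and the two enol carbons C-3 and C-5. No other stereocentre exists to relay chirality to it, so an external controller must set it. C-4 is stereogenic only because its ring neighbours differ one bond further out: C-2 carries the acetyl group and C-6 the bridge. Any intermediate in which the two flanks of C-4 become alike is achiral, so the acetyl carbons must be attached before ring A is closed.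

Ring B has two equivalent free carbons, whereas rings A and C have one each, so the order of bridging decides whether mixtures arise. The pyran oxygen of ring C must sit ortho to the butanoyl group, which is a regiochemical question in its own right.

Several groups are fragile:
- The geranyl alkenes and the chromene alkene cyclise onto neighbouring enol or phenol oxygens in strong acid.
- Methylene bridges between phloroglucinol rings cleave and recombine in base or on long heating.
- The enolised triketone loses acyl groups under hot alkoxide.

The key step rests on C-4 carrying two alkyl groups and two carbons at the carbonyl oxidation level. With C-5 read as a former ketone carbon and C-3 as a former ester carbon, C-4 is the alpha carbon of an alpha,alpha-dialkylated beta-keto ester. Such a centre can be made by alkylating a chiral enamine and cannot racemise afterwards.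

## Retrosynthesis

**Ring A to bridge bond.** Target 25 is cut first at the bond between C-6 of ring A and its bridge carbon, giving ring A 13 and the ring B–ring C dimer as its Mannich base 24. This cut comes last in the forward sense because 13 is the only chiral and the most laboriously made fragment, and because each partner then has exactly one reactive site: 13 one ring CH, 24 one aminomethyl group. The forward reaction must generate the ring B ortho-quinone methide under conditions mild enough not to disturb the bridge already present.

**Ring B to ring C bridge.** Mannich base 24 comes from dimer 23 and N,N-dimethylmethaniminium iodide 21. Dimer 23 is cut at the bond between ring B and the bridge carbon, giving the ring C Mannich base 22 and butanoylphloroglucinol 16. Ring B is the symmetric partner, so it must be the nucleophile and be used in excess; ring C has one free carbon and therefore carries the leaving group. Mannich base 22 comes from chromene 20 and 21.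

**Ring C.** Chromene 20 is the deprotected form of bis-MOM chromene 19. The pyran ring of 19 is cut at the aryl–C-4 bond and the O-1–C-2 bond, leading to phenol 17 and 3-methylbut-2-enal 18. In 17 only the hydroxyl ortho to the ketone is free, so only that oxygen can enter the pyran ring; this settles the regiochemistry that an unprotected triol would leave open. Phenol 17 comes from 16 by double MOM protection, and 16 from phloroglucinol 14 and butanoyl chloride 15.

**Ring A closure.** Ring A 13 is cut at the C-2–C-3 bond, between the acetyl-bearing carbon and the enol carbon next to the quaternary centre, giving the open-chain trioxo ester 12. Among the six ring bonds this is the only cut that leaves C-4 flanked by two different carbonyl carbons (an ester and a ketone) and keeps the acetyl carbons in the chain. The forward reaction is a Claisen condensation of the doubly activated methylene onto the ester. No other carbanion of 12 can reach an electrophile through a six-membered ring without deprotonation of the terminal methyl.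

**Chain extension.** Trioxo ester 12 is the unmasked form of ketal 11. Cutting 11 between the former ketone methyl and the next carbonyl gives keto ester 8 and the four-carbon N-methoxy-N-methylamide 10, made from ester 9. Adding the four carbons as one masked acetoacetyl unit is preferred to two successive acetylations. After a single acetylation the chain would end in a free methyl ketone whose carbanion could close onto the ester before the last two carbons arrive, and a ring closed at that stage would have two identical flanks at the quaternary carbon. With 10 the carbon that later attacks the ester is never a terminal methyl.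

**The quaternary carbon (key disconnection).** Keto ester 8 is cut at the bond between the quaternary carbon and its methyl group, giving the chelated enamine 5 and iodomethane 6, with imine 7 as the species hydrolysed in the flask. The auxiliary turns a prochiral tetrasubstituted enolate, which has no inherent facial bias, into a rigid lithium chelate with distinct faces. The two alkyl groups are distinguished by their order of introduction. The forward reaction needs carbon alkylation, high facial selectivity and a hydrolysis that spares both esters.

**Enamine and its precursors.** Enamine 5 comes from racemic methyl 2-geranylacetoacetate 3 and tert-butyl L-valinate 4. The stereocentre of 3 vanishes in the enamine, so its racemic nature is of no consequence. Keto ester 3 comes from methyl acetoacetate 1 and geranyl bromide 2.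

## Roads not taken

**Alternative 1:** This plan centres on ring C. It cuts the aryl–C-4 and O-1–C-2 bonds of the pyran back to the 1,1-dimethylpropargyl ether A1 of the chelated hydroxyl. Heating A1 should trigger a [3,3] rearrangement, a 1,5-hydrogen shift and an oxa-6π electrocyclisation to give the bis-MOM chromene A2, which is the same compound as 19.
- Merits: the regiochemistry is fixed by the oxygen that carries the propargyl group, and the carbon–carbon bond forms intramolecularly, so it does not depend on the nucleophilicity of an acylated, hydrogen-bonded phenol.
- Weak points: etherification of that hindered hydroxyl with a tertiary propargylic electrophile is slow, and two steps replace one. As the central idea it addresses the least demanding ring and leaves the quaternary stereocentre and both bridges unaddressed.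
- Comparison: for the pyran ring alone this road is the more reliable. The chosen plan sets one step fewer against it, has the same regiochemical guarantee (only one hydroxyl of 17 is free), and keeps the cascade as its fallback.

**Alternative 2:** This plan cuts ring A between the acetyl-bearing carbon and the neighbouring enol carbon. The doubly activated methylene of the trioxo ester A3 attacks the ester carbonyl to give ring A, A4. A3 and A4 are identical with 12 and 13.
- Merits: the closure is biomimetic, brings every ring A substituent in one chain, and has only one feasible six-membered mode because the alpha carbon of the ester is quaternary.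
- Weak points: it creates no stereocentre and cannot influence the existing one. The plan presupposes an enantiopure quaternary carbon without saying where it comes from, and it does not say how the chain is assembled without passing through a ring with two identical flanks.
- Comparison: as a ring-forming step it is exactly as good as the chosen plan, because it is step 7 of the chosen plan. What the chosen plan adds is the origin of the configuration and a chain assembly that protects it.

**Alternative 3:** This plan builds ring A onto ring B. The lithium enolate of a quaternary keto ester is acylated by the lactone carbonyl of the ring B dihydrocoumarin A6, and the resulting diketone dianion closes onto the methyl ester. The product is the ring A–methylene–ring B compound A7, still lacking the acetyl group.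
- Merits: one bridge is made by irreversible carbonyl chemistry and not by ortho-quinone methide trapping, so it cannot scramble, and the annulation is convergent.
- Weak points:
  - The bridge carbon ends up next to the ester-derived carbon. The plan therefore needs the S keto ester A5, the mirror image of 8; this costs nothing but must be noticed.
  - The acetyl group has to be introduced late at the free ring A carbon in the presence of phenols, where oxygen acylation competes.
  - The MOM ethers must be removed with acid while the geranyl chain sits next to an enol, the setting in which acid closes a pyran ring.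
  - A6 needs a synthesis of its own, and the second bridge still requires the Mannich chemistry.
- Comparison: this road is better in the security of the ring A–ring B bridge. The chosen plan sets against it that the acetyl group is in place before ring A exists, that no protecting group is removed once the geranyl group and the enols are together, and that every bridging step joins partners with one reactive site each.

Key step: step 3

## Assumptions

- Sense of induction in step 3: in the lithium chelate the strongly bound ligand (Me2N)3PO is taken to occupy the lithium face remote from the isopropyl group, so that iodomethane enters from the isopropyl face. For the L-valine auxiliary this corresponds to R at the new centre. If the first batch shows the opposite sense, the same step with tert-butyl D-valinate supplies 8 with no other change.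
- Enolised tri- and tetracarbonyl compounds are drawn in one tautomeric form, and stereodescriptors refer to that form.

## Route

**Step 1**
Reactants: 1 methyl acetoacetate; 2 geranyl bromide
Product: 3 methyl (4E)-2-acetyl-5,9-dimethyldeca-4,8-dienoate (methyl 2-geranylacetoacetate, racemic)
Conditions: NaH, THF, 0 °C; then 2 (1 in 1.5-fold excess), 0 °C → rt
Reagents that add atoms: none
Why: Acetoacetic ester alkylation; the stabilised enolate displaces the primary allylic bromide at carbon with retention of the E alkene, and the excess of 1 suppresses dialkylation.

**Step 2**
Reactants: 3 methyl 2-geranylacetoacetate; 4 tert-butyl L-valinate (free base)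
Product: 5 tert-butyl N-[(2Z,5E)-3-(methoxycarbonyl)-6,10-dimethylundeca-2,5,9-trien-2-yl]-L-valinate
Conditions: cat. BF3·OEt2, toluene, reflux, Dean–Stark trap
Reagents that add atoms: none
Why: Acid-catalysed condensation of a beta-keto ester with a primary amine to the vinylogous carbamate, driven by azeotropic removal of water; the N–H to ester carbonyl hydrogen bond fixes the Z geometry, and the stereocentre of 3 disappears.

**Step 3**
Reactants: 5 chelated enamine; 6 iodomethane
Product: 8 methyl (2R,4E)-2-acetyl-2,5,9-trimethyldeca-4,8-dienoate, via C-methylated valine imine 7 (not isolated)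
Conditions: LiN(i-Pr)2, toluene, −78 °C; (Me2N)3PO (1.2 equiv); MeI, −78 → −40 °C; then 1 M aq. HCl, rt
Reagents that add atoms: iodomethane 6 (CI); water (O)
Why: Lithium diisopropylamide removes the N–H proton of the Z enamino ester and gives a lithium aza-enolate in which lithium is held by nitrogen, by the methyl ester carbonyl in a six-membered chelate and by the tert-butyl ester carbonyl of the valine arm in a five-membered chelate, so the nucleophilic carbon has one geometry and the isopropyl group lies on one face of a rigid bicyclic chelate. The fourth lithium site is taken by (Me2N)3PO on the face away from the isopropyl group, and iodomethane should therefore alkylate C-3 from the isopropyl face to give imine 7 with the R configuration at the new quaternary carbon; the closest known reaction type is the diastereoselective alkylation of lithiated valine tert-butyl ester enamines of alpha-alkyl beta-keto esters. No ring is closed in this step. The single new stereocentre is controlled by the valine stereocentre through the chelate and by the ligand regime: a weakly bound ligand such as THF is displaced by the halide and sends the electrophile to the other face, so ethereal solvents must be excluded. The step needs carbon over nitrogen alkylation, which the soft aza-enolate carbon and the small, reactive iodomethane provide, and it needs the two alkyl groups to be told apart, which their order of introduction secures. Dilute acid then hydrolyses the imine and leaves both esters intact, and auxiliary 4 is recovered from the aqueous phase after basification. The product has no alpha hydrogen and cannot racemise.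

**Step 4**
Reactants: 9 ethyl 2-(2-methyl-1,3-dioxolan-2-yl)acetate
Product: 10 N-methoxy-N-methyl-2-(2-methyl-1,3-dioxolan-2-yl)acetamide
Conditions: MeNH(OMe)·HCl, i-PrMgCl, THF, −20 → 0 °C
Reagents that add atoms: N,O-dimethylhydroxylamine hydrochloride (CNOC.Cl)
Why: Direct aminolysis of an ester by the chloromagnesium amide of N,O-dimethylhydroxylamine formed in the flask; the ketal is inert to these basic conditions.

**Step 5**
Reactants: 8 (R)-keto ester; 10 N-methoxy-N-methylamide
Product: 11 methyl (2R)-2-[(2E)-3,7-dimethylocta-2,6-dien-1-yl]-2-methyl-6-(2-methyl-1,3-dioxolan-2-yl)-3,5-dioxohexanoate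
Conditions: LiN(i-Pr)2 (1.1 equiv), THF, −78 °C; then 10 (1.5 equiv), −78 → 0 °C; aq. NH4Cl
Reagents that add atoms: none
Why: The only alpha hydrogens of 8 are on the acetyl methyl, so a single kinetic enolate forms; its Claisen-type acylation by the N-methoxy-N-methylamide stops at the chelated tetrahedral adduct, which releases the beta-diketone only on work-up. The ketal keeps the last carbonyl masked, and the carbon that will later attack the ester is never a free methyl, so no premature ring closure can erase the stereocentre.

**Step 6**
Reactants: 11 diketone ketal
Product: 12 methyl (2R)-2-[(2E)-3,7-dimethylocta-2,6-dien-1-yl]-2-methyl-3,5,7-trioxooctanoate (as enol tautomers)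
Conditions: 1 M aq. HCl, THF, rt, short reaction time
Reagents that add atoms: water (O)
Why: Acid-catalysed ketal hydrolysis; dilute acid at room temperature should spare the trisubstituted alkenes and the methyl ester, and the short contact time limits cyclodehydration of the triketone to a 4-pyranone.

**Step 7**
Reactants: 12 trioxo ester
Product: 13 (4R)-2-acetyl-4-[(2E)-3,7-dimethylocta-2,6-dien-1-yl]-3,5-dihydroxy-4-methylcyclohexa-2,5-dien-1-one (ring A)
Conditions: KOt-Bu (3 equiv), THF, 0 °C → rt; then 1 M aq. HCl
Reagents that add atoms: none
Why: Intramolecular Claisen (Dieckmann-type) condensation: the methylene between the two outer ketones attacks the ester through a six-membered transition state, and deprotonation of the product triketone makes the closure irreversible. The quaternary alpha carbon blocks the aldol mode open to ordinary trioxo esters, and no bond to the stereocentre is broken.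

**Step 8**
Reactants: 14 phloroglucinol; 15 butanoyl chloride
Product: 16 1-(2,4,6-trihydroxyphenyl)butan-1-one
Conditions: AlCl3 (3 equiv), PhNO2–CH2Cl2, rt → 45 °C; aq. HCl work-up
Reagents that add atoms: none
Why: Friedel–Crafts acylation of phloroglucinol; the first acyl group deactivates the ring against a second.

**Step 9**
Reactants: 16 butanoylphloroglucinol
Product: 17 1-[2-hydroxy-4,6-bis(methoxymethoxy)phenyl]butan-1-one
Conditions: MOMCl (2.2 equiv), i-Pr2NEt, CH2Cl2, 0 °C → rt
Reagents that add atoms: chloromethyl methyl ether (COCCl)
Why: Phenol etherification; the para hydroxyl and one ortho hydroxyl react, after which the remaining ortho hydroxyl is locked in a hydrogen bond to the ketone and is the least nucleophilic, so protection stops at the bis-ether and leaves free exactly the oxygen destined for the pyran ring.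

**Step 10**
Reactants: 17 mono-phenol; 18 3-methylbut-2-enal
Product: 19 1-[5,7-bis(methoxymethoxy)-2,2-dimethyl-2H-chromen-8-yl]butan-1-one
Conditions: 18 (3 equiv), pyridine, 120 °C, sealed tube
Reagents that add atoms: none
Why: Pyridine-mediated chromenylation: aldol-type attack of the ring carbon ortho to the free hydroxyl on the enal, dehydration to an ortho-quinone methide and oxa-6π electrocyclisation. With one free hydroxyl and one adjacent ring CH, only the 8-acyl chromene can form.

**Step 11**
Reactants: 19 bis-MOM chromene
Product: 20 1-(5,7-dihydroxy-2,2-dimethyl-2H-chromen-8-yl)butan-1-one (ring C)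
Conditions: 3 M aq. HCl, MeOH, 40 °C
Reagents that add atoms: none
Why: Acid-catalysed acetal exchange with methanol removes both MOM groups; the 2,2-dimethylchromene is expected to tolerate dilute methanolic acid at this temperature.

**Step 12**
Reactants: 20 ring C; 21 N,N-dimethylmethaniminium iodide
Product: 22 1-[6-[(dimethylamino)methyl]-5,7-dihydroxy-2,2-dimethyl-2H-chromen-8-yl]butan-1-one
Conditions: Me2N=CH2+ I− (1.05 equiv), MeCN–CH2Cl2, 0 °C → rt; aq. NaHCO3
Reagents that add atoms: N,N-dimethylmethaniminium iodide 21 (C=[N+](C)C.[I-])
Why: Mannich aminomethylation of a phloroglucinol-type ring; C-6, flanked by two hydroxyls, is the only free aromatic carbon.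

**Step 13**
Reactants: 22 ring C Mannich base; 16 butanoylphloroglucinol
Product: 23 1-[3-[(8-butanoyl-5,7-dihydroxy-2,2-dimethyl-2H-chromen-6-yl)methyl]-2,4,6-trihydroxyphenyl]butan-1-one (ring B–ring C dimer)
Conditions: 16 (4 equiv), 1,4-dioxane, 90 °C, argon stream
Reagents that add atoms: none
Why: Thermal loss of dimethylamine from the ortho-hydroxybenzylamine gives the ring C ortho-quinone methide, which is trapped by Michael addition of a free ring carbon of 16. The excess of 16 is needed because its two free carbons are equivalent; unreacted 16 is recovered.

**Step 14**
Reactants: 23 ring B–ring C dimer; 21 N,N-dimethylmethaniminium iodide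
Product: 24 1-[3-[(8-butanoyl-5,7-dihydroxy-2,2-dimethyl-2H-chromen-6-yl)methyl]-5-[(dimethylamino)methyl]-2,4,6-trihydroxyphenyl]butan-1-one
Conditions: Me2N=CH2+ I− (1.05 equiv), MeCN–CH2Cl2, 0 °C → rt; aq. NaHCO3
Reagents that add atoms: N,N-dimethylmethaniminium iodide 21 (C=[N+](C)C.[I-])
Why: Mannich aminomethylation at the single remaining aromatic CH of ring B; ring C is fully substituted, and the product has no free nucleophilic carbon with which to self-condense.

**Step 15**
Reactants: 24 dimer Mannich base; 13 ring A
Product: 25 (4R)-2-acetyl-6-[[3-butanoyl-5-[(8-butanoyl-5,7-dihydroxy-2,2-dimethyl-2H-chromen-6-yl)methyl]-2,4,6-trihydroxyphenyl]methyl]-4-[(2E)-3,7-dimethylocta-2,6-dien-1-yl]-3,5-dihydroxy-4-methylcyclohexa-2,5-dien-1-one (CNP0103039.1)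
Conditions: 13 (1.1 equiv), 1,4-dioxane, 80 °C, argon stream
Reagents that add atoms: none
Why: The acidic enol of 13 protonates the benzylic amine of 24, dimethylamine leaves to give the ring B ortho-quinone methide, and C-6 of ring A, its only ring CH, adds in Michael fashion (Mannich base alkylation of a cyclic triketone). Each partner has one reactive site, no stereocentre is formed and the quaternary carbon is untouched.

## Compound list

1 | methyl 3-oxobutanoate (methyl acetoacetate) | COC(=O)CC(C)=O | starting material
2 | (2E)-1-bromo-3,7-dimethylocta-2,6-diene (geranyl bromide) | BrC/C=C(\C)CCC=C(C)C | starting material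
3 | methyl (4E)-2-acetyl-5,9-dimethyldeca-4,8-dienoate, racemic | COC(=O)C(C/C=C(\C)CCC=C(C)C)C(C)=O | intermediate
4 | tert-butyl L-valinate (free base) | CC(C)[C@H](N)C(=O)OC(C)(C)C | starting material
5 | tert-butyl N-[(2Z,5E)-3-(methoxycarbonyl)-6,10-dimethylundeca-2,5,9-trien-2-yl]-L-valinate | COC(=O)/C(C/C=C(\C)CCC=C(C)C)=C(/C)N[C@@H](C(C)C)C(=O)OC(C)(C)C | intermediate
6 | iodomethane | CI | starting material
7 | tert-butyl N-[(3R,5E)-3-(methoxycarbonyl)-3,6,10-trimethylundeca-5,9-dien-2-ylidene]-L-valinate | CC(=N[C@@H](C(C)C)C(=O)OC(C)(C)C)[C@@](C)(C/C=C(\C)CCC=C(C)C)C(=O)OC | intermediate (not isolated)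
8 | methyl (2R,4E)-2-acetyl-2,5,9-trimethyldeca-4,8-dienoate | CC(=O)[C@@](C)(C/C=C(\C)CCC=C(C)C)C(=O)OC | intermediate
9 | ethyl 2-(2-methyl-1,3-dioxolan-2-yl)acetate | CCOC(=O)CC1(C)OCCO1 | starting material
10 | N-methoxy-N-methyl-2-(2-methyl-1,3-dioxolan-2-yl)acetamide | CON(C)C(=O)CC1(C)OCCO1 | intermediate
11 | methyl (2R)-2-[(2E)-3,7-dimethylocta-2,6-dien-1-yl]-2-methyl-6-(2-methyl-1,3-dioxolan-2-yl)-3,5-dioxohexanoate | CC1(OCCO1)CC(=O)CC(=O)[C@@](C)(C/C=C(\C)CCC=C(C)C)C(=O)OC | intermediate
12 | methyl (2R)-2-[(2E)-3,7-dimethylocta-2,6-dien-1-yl]-2-methyl-3,5,7-trioxooctanoate | CC(=O)CC(=O)CC(=O)[C@@](C)(C/C=C(\C)CCC=C(C)C)C(=O)OC | intermediate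
13 | (4R)-2-acetyl-4-[(2E)-3,7-dimethylocta-2,6-dien-1-yl]-3,5-dihydroxy-4-methylcyclohexa-2,5-dien-1-one | C1=C(O)[C@@](C)(C/C=C(\C)CCC=C(C)C)C(O)=C(C(C)=O)C1=O | intermediate
14 | benzene-1,3,5-triol (phloroglucinol) | Oc1cc(O)cc(O)c1 | starting material
15 | butanoyl chloride | CCCC(Cl)=O | starting material
16 | 1-(2,4,6-trihydroxyphenyl)butan-1-one | CCCC(=O)c1c(O)cc(O)cc1O | intermediate
17 | 1-[2-hydroxy-4,6-bis(methoxymethoxy)phenyl]butan-1-one | CCCC(=O)c1c(O)cc(OCOC)cc1OCOC | intermediate
18 | 3-methylbut-2-enal | CC(C)=CC=O | starting material
19 | 1-[5,7-bis(methoxymethoxy)-2,2-dimethyl-2H-chromen-8-yl]butan-1-one | CCCC(=O)c1c(OCOC)cc(OCOC)c2C=CC(C)(C)Oc12 | intermediate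
20 | 1-(5,7-dihydroxy-2,2-dimethyl-2H-chromen-8-yl)butan-1-one | CCCC(=O)c1c(O)cc(O)c2C=CC(C)(C)Oc12 | intermediate
21 | N,N-dimethylmethaniminium iodide | C=[N+](C)C.[I-] | starting material
22 | 1-[6-[(dimethylamino)methyl]-5,7-dihydroxy-2,2-dimethyl-2H-chromen-8-yl]butan-1-one | CCCC(=O)c1c(O)c(CN(C)C)c(O)c2C=CC(C)(C)Oc12 | intermediate
23 | 1-[3-[(8-butanoyl-5,7-dihydroxy-2,2-dimethyl-2H-chromen-6-yl)methyl]-2,4,6-trihydroxyphenyl]butan-1-one | CCCC(=O)c1c(O)cc(O)c(Cc2c(O)c3c(c(C(=O)CCC)c2O)OC(C)(C)C=C3)c1O | intermediate
24 | 1-[3-[(8-butanoyl-5,7-dihydroxy-2,2-dimethyl-2H-chromen-6-yl)methyl]-5-[(dimethylamino)methyl]-2,4,6-trihydroxyphenyl]butan-1-one | CCCC(=O)c1c(O)c(CN(C)C)c(O)c(Cc2c(O)c3c(c(C(=O)CCC)c2O)OC(C)(C)C=C3)c1O | intermediate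
25 | (4R)-2-acetyl-6-[[3-butanoyl-5-[(8-butanoyl-5,7-dihydroxy-2,2-dimethyl-2H-chromen-6-yl)methyl]-2,4,6-trihydroxyphenyl]methyl]-4-[(2E)-3,7-dimethylocta-2,6-dien-1-yl]-3,5-dihydroxy-4-methylcyclohexa-2,5-dien-1-one | CCCC(=O)c1c(O)c(CC2=C(O)[C@@](C)(C/C=C(\C)CCC=C(C)C)C(O)=C(C(C)=O)C2=O)c(O)c(Cc2c(O)c3c(c(C(=O)CCC)c2O)OC(C)(C)C=C3)c1O | target

## Step count and risks

Total step count: 15. Longest linear sequence: 8 steps (14 to 25 through steps 8 to 15). The ring A arm runs through steps 1, 2, 3, 5, 6, 7 and 15 (7 steps), with step 4 as a one-step side branch.

**Step 3 (key step).** Most likely failure: insufficient or inverted facial selectivity. The alpha substituent already on the enamine is a geranyl group, larger than the substituents for which the chelate model is best supported, and iodomethane is the smallest electrophile, so the preference for one lithium face may be weaker; partial nitrogen methylation is a lesser concern. Fallback: exchange the roles of the two alkyl groups. Starting from 4, condensation with commercial methyl 2-methyl-3-oxobutanoate F1 should give tert-butyl N-[(2Z)-3-(methoxycarbonyl)but-2-en-2-yl]-L-valinate F2. F2 is lithiated with LiN(i-Pr)2 and alkylated with geranyl bromide 2 in toluene–THF without (Me2N)3PO. Under this weak-ligand regime the allylic bromide should enter from the face away from the isopropyl group; because the resident and the incoming group have changed places, this again corresponds to R. The sequence passes through imine 7 and returns to the route at 8.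

**Step 5.** Most likely failure: incomplete acylation. The enolate of a methyl ketone is a modest nucleophile towards an N-methoxy-N-methylamide, and any diketone set free early quenches enolate by proton transfer. Fallback: an aldol and oxidation sequence. Amide 10 is reduced with i-Bu2AlH (THF, −78 °C) to 2-(2-methyl-1,3-dioxolan-2-yl)acetaldehyde F3. F3 is added to the lithium enolate of 8 to give methyl (2R)-2-[(2E)-3,7-dimethylocta-2,6-dien-1-yl]-5-hydroxy-2-methyl-6-(2-methyl-1,3-dioxolan-2-yl)-3-oxohexanoate F4 as a mixture of carbinol epimers. Oxidation of F4 with Dess–Martin periodinane returns to the route at 11.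

**Step 7.** Most likely failure: diversion of the free triketone into other cyclisation modes. These are aldol closure of the terminal methyl onto the hindered ketone with aromatisation, oxygen acylation to a pyranone, or loss of an acyl group by retro-Claisen cleavage; all are possible because the ester to be attacked is neopentyl-like. Fallback: close the ring before unmasking. Starting from 11, the dianion formed with LiN(i-Pr)2 (3 equiv, THF, −78 → 0 °C) should undergo the same Dieckmann-type closure to (4R)-4-[(2E)-3,7-dimethylocta-2,6-dien-1-yl]-3,5-dihydroxy-4-methyl-2-(2-methyl-1,3-dioxolan-2-yl)cyclohexa-2,5-dien-1-one F5, in which no aldol mode exists because the last carbonyl is still a ketal. Hydrolysis of F5 with 1 M aq. HCl in THF returns to the route at 13, bypassing 12.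

**Step 10.** Most likely failure: low conversion in the intermolecular carbon–carbon bond formation, since the only free hydroxyl of 17 is hydrogen-bonded and the ring is deactivated by the ketone. Fallback: the propargyl ether cascade. Starting from 17, alkylation of the oxygen with 3-chloro-3-methylbut-1-yne (K2CO3, KI, cat. CuI, acetone, reflux) gives 1-[2-[(2-methylbut-3-yn-2-yl)oxy]-4,6-bis(methoxymethoxy)phenyl]butan-1-one F6. Heating F6 in xylene at 140 °C should give, by [3,3] rearrangement, 1,5-hydrogen shift and electrocyclisation, the chromene 19, where the route is rejoined.

**Step 15.** Most likely failure: scrambling of the methylene bridge already present. Heating 24 with liberated amine can cleave the ring B–ring C bridge by retro-Michael fragmentation and recombine the pieces, and oxygen alkylation of the enol may compete. Fallback: invert the roles of the partners so that the dimer is never turned into an ortho-quinone methide. Starting from 13, aminomethylation with 21 gives (4R)-2-acetyl-6-[(dimethylamino)methyl]-4-[(2E)-3,7-dimethylocta-2,6-dien-1-yl]-3,5-dihydroxy-4-methylcyclohexa-2,5-dien-1-one F7. The Mannich base of a cyclic triketone loses dimethylamine under milder conditions, and warming F7 with 23 in 1,4-dioxane at 50 °C should deliver 25 directly.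

## Further compounds

F1 | step 3 | methyl 2-methyl-3-oxobutanoate | COC(=O)C(C)C(C)=O
F2 | step 3 | tert-butyl N-[(2Z)-3-(methoxycarbonyl)but-2-en-2-yl]-L-valinate | COC(=O)/C(C)=C(/C)N[C@@H](C(C)C)C(=O)OC(C)(C)C
F3 | step 5 | 2-(2-methyl-1,3-dioxolan-2-yl)acetaldehyde | CC1(CC=O)OCCO1
F4 | step 5 | methyl (2R)-2-[(2E)-3,7-dimethylocta-2,6-dien-1-yl]-5-hydroxy-2-methyl-6-(2-methyl-1,3-dioxolan-2-yl)-3-oxohexanoate (C-5 epimers) | CC1(OCCO1)CC(O)CC(=O)[C@@](C)(C/C=C(\C)CCC=C(C)C)C(=O)OC
F5 | step 7 | (4R)-4-[(2E)-3,7-dimethylocta-2,6-dien-1-yl]-3,5-dihydroxy-4-methyl-2-(2-methyl-1,3-dioxolan-2-yl)cyclohexa-2,5-dien-1-one | C1=C(O)[C@@](C)(C/C=C(\C)CCC=C(C)C)C(O)=C(C2(C)OCCO2)C1=O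
F6 | step 10 | 1-[2-[(2-methylbut-3-yn-2-yl)oxy]-4,6-bis(methoxymethoxy)phenyl]butan-1-one | CCCC(=O)c1c(OC(C)(C)C#C)cc(OCOC)cc1OCOC
F7 | step 15 | (4R)-2-acetyl-6-[(dimethylamino)methyl]-4-[(2E)-3,7-dimethylocta-2,6-dien-1-yl]-3,5-dihydroxy-4-methylcyclohexa-2,5-dien-1-one | CN(C)CC1=C(O)[C@@](C)(C/C=C(\C)CCC=C(C)C)C(O)=C(C(C)=O)C1=O
A1 | alternative 1 | 1-[2-[(2-methylbut-3-yn-2-yl)oxy]-4,6-bis(methoxymethoxy)phenyl]butan-1-one | CCCC(=O)c1c(OC(C)(C)C#C)cc(OCOC)cc1OCOC
A2 | alternative 1 | 1-[5,7-bis(methoxymethoxy)-2,2-dimethyl-2H-chromen-8-yl]butan-1-one | CCCC(=O)c1c(OCOC)cc(OCOC)c2C=CC(C)(C)Oc12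
A3 | alternative 2 | methyl (2R)-2-[(2E)-3,7-dimethylocta-2,6-dien-1-yl]-2-methyl-3,5,7-trioxooctanoate | CC(=O)CC(=O)CC(=O)[C@@](C)(C/C=C(\C)CCC=C(C)C)C(=O)OC
A4 | alternative 2 | (4R)-2-acetyl-4-[(2E)-3,7-dimethylocta-2,6-dien-1-yl]-3,5-dihydroxy-4-methylcyclohexa-2,5-dien-1-one | C1=C(O)[C@@](C)(C/C=C(\C)CCC=C(C)C)C(O)=C(C(C)=O)C1=O
A5 | alternative 3 | methyl (2S,4E)-2-acetyl-2,5,9-trimethyldeca-4,8-dienoate | CC(=O)[C@](C)(C/C=C(\C)CCC=C(C)C)C(=O)OC
A6 | alternative 3 | 8-butanoyl-5,7-bis(methoxymethoxy)-3,4-dihydro-2H-chromen-2-one | CCCC(=O)c1c(OCOC)cc(OCOC)c2CCC(=O)Oc12
A7 | alternative 3 | (4S)-2-[[3-butanoyl-2-hydroxy-4,6-bis(methoxymethoxy)phenyl]methyl]-4-[(2E)-3,7-dimethylocta-2,6-dien-1-yl]-3,5-dihydroxy-4-methylcyclohexa-2,5-dien-1-one | CCCC(=O)c1c(O)c(CC2=C(O)[C@@](C)(C/C=C(\C)CCC=C(C)C)C(O)=CC2=O)c(OCOC)cc1OCOC
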